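**Strategy.** Everything rests on the oxirane C–C bond, the edge shared by the oxirane and the cyclopentane ring (methyl-bearing quaternary carbon to oxirane CH). It is formed last by an intramolecular sulfur-ylide epoxidation: a monocyclic cycloheptane carrying a CH2–S+Ph2 arm and, on the neighbouring ring carbon, a trans acetonyl arm is deprotonated; the ylide adds to the methyl ketone and the alkoxide expels Ph2S. One operation thus closes cyclopentane and oxirane and sets both oxirane stereocentres from the two ring-fusion centres. The cycloheptane is grown from (S)-cryptone, whose single stereocentre comes from organocatalysis and relays all others.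

Key step: step 16

Assumption: the (S)-diarylprolinol silyl ether is taken to give the (S)-aldehyde 3, the electrophile entering the enamine face away from the diarylsiloxymethyl group as in its other Michael additions; the mirror-image catalyst would be used if the sense proved opposite.

Starting materials 1, 2 and 16 are commercial.

Step 1
Reactants: 1 3-methylbutanal; 2 but-3-en-2-one
Product: 4 (4S)-4-(propan-2-yl)cyclohex-2-en-1-one, via keto aldehyde 3 (not isolated)
Conditions: (S)-2-[diphenyl(trimethylsilyloxy)methyl]pyrrolidine (10 mol %), ethyl 3,4-dihydroxybenzoate (20 mol %), neat, 4 °C; then LiOH, i-PrOH, rt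
Reagents that add atoms: none
Why: Enamine-catalysed Michael addition sets the isopropyl-bearing stereocentre by catalyst control, and intramolecular aldol condensation of the methyl ketone onto the aldehyde then closes the cyclohexenone without touching that centre.

Step 2
Reactants: 4 (4S)-4-(propan-2-yl)cyclohex-2-en-1-one
Product: 5 trimethyl{[(3S,4S)-3-(2-methylprop-2-en-1-yl)-4-(propan-2-yl)cyclohex-1-en-1-yl]oxy}silane
Conditions: CH2=C(CH3)CH2MgCl, CuBr·SMe2, LiCl, Me3SiCl, THF, −78 °C; Et3N work-up
Reagents that add atoms: 2-methylallylmagnesium chloride, C=C(C)C[Mg]Cl; chlorotrimethylsilane, C[Si](C)(C)Cl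
Why: Copper-mediated conjugate allylation should deliver the 2-methylallyl group anti to the adjacent isopropyl group (3,4-trans), and silyl trapping fixes the enolate regiospecifically for the ring expansion.

Step 3
Reactants: 5 silyl enol ether
Product: 6 trimethyl{[5-(2-methylprop-2-en-1-yl)-4-(propan-2-yl)bicyclo[4.1.0]heptan-1-yl]oxy}silane (4,5-trans as in 5; cyclopropane anti to the 2-methylallyl group)
Conditions: Et2Zn, CH2I2, CH2Cl2, 0 °C
Reagents that add atoms: diiodomethane, ICI
Why: Simmons–Smith cyclopropanation (Furukawa conditions) is fastest at the electron-rich silyl enol ether, so the isolated alkene should be spared; the cyclopropane face is irrelevant because both new centres are lost in step 4.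

Step 4
Reactants: 6 siloxycyclopropane
Product: 8 (4R,5S)-4-(2-methylprop-2-en-1-yl)-5-(propan-2-yl)cyclohept-2-en-1-one, via β-chloro ketone 7 (not isolated)
Conditions: FeCl3, DMF, 0 °C to rt; then NaOAc, MeOH, reflux
Reagents that add atoms: none
Why: Saegusa–Ito ring expansion, in which one-electron oxidation cleaves the internal cyclopropane bond to a β-keto radical that is chlorinated and acetate then eliminates HCl, inserts one CH2 between the carbonyl and the former α-carbon and gives the conjugated cycloheptenone.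

Step 5
Reactants: 8 cycloheptenone
Product: 9 (3R,4S,5S)-3-ethenyl-4-(2-methylprop-2-en-1-yl)-5-(propan-2-yl)cycloheptan-1-one
Conditions: CH2=CHMgBr, CuI (20 mol %), THF, −40 °C; aq NH4Cl
Reagents that add atoms: vinylmagnesium bromide, C=C[Mg]Br
Why: Copper-catalysed 1,4-addition of the vinyl Grignard reagent should occur anti to the neighbouring 2-methylallyl group, giving the alternating all-trans arrangement of vinyl, 2-methylallyl and isopropyl.

Step 6
Reactants: 9 cycloheptanone
Product: 10 (4R,5R,6R)-6-ethenyl-5-(2-methylprop-2-en-1-yl)-4-(propan-2-yl)cyclohept-2-en-1-one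
Conditions: LiN(i-Pr)2, THF, −78 °C; then PhS(Cl)=N-t-Bu, −78 °C
Reagents that add atoms: none
Why: Kinetic deprotonation should take the less hindered α-CH2 (remote from the vinyl-bearing carbon), and Mukaiyama dehydrogenation of that lithium enolate by the sulfinimidoyl chloride gives the enone conjugated toward the isopropyl side.

Step 7
Reactants: 10 enone
Product: 11 (4R,5R,6R)-6-ethenyl-1-methyl-5-(2-methylprop-2-en-1-yl)-4-(propan-2-yl)cyclohept-2-en-1-ol (both C1 epimers)
Conditions: MeLi, Et2O, −78 °C; aq NH4Cl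
Reagents that add atoms: methyllithium, [Li]C
Why: Methyllithium adds 1,2 to the enone, and the configuration of the new carbinol does not matter because it is erased in step 8.

Step 8
Reactants: 11 tertiary allylic alcohol
Product: 12 (5R,6R,7S)-5-ethenyl-3-methyl-6-(2-methylprop-2-en-1-yl)-7-(propan-2-yl)cyclohept-2-en-1-one
Conditions: pyridinium chlorochromate (C5H5NH)[CrO3Cl], 4 Å molecular sieves, CH2Cl2, rt
Reagents that add atoms: pyridinium chlorochromate, c1cc[nH+]cc1.[O-][Cr](=O)(=O)Cl
Why: Babler–Dauben oxidative transposition, in which the tertiary allylic chromate ester undergoes a [3,3] shift and is oxidised, moves the oxygen to the carbon next to the isopropyl-bearing centre and leaves the methyl on the β-carbon.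

Step 9
Reactants: 12 transposed enone
Product: 13 (1S,5R,6R,7S)-5-ethenyl-3-methyl-6-(2-methylprop-2-en-1-yl)-7-(propan-2-yl)cyclohept-2-en-1-ol
Conditions: LiBH(s-Bu)3, THF, −78 °C
Reagents that add atoms: none
Why: The bulky borohydride should reduce the β,β-disubstituted enone 1,2 from the face opposite the adjacent isopropyl group, giving the allylic alcohol cis to isopropyl.

Step 10
Reactants: 13 allylic alcohol
Product: 14 (1S,2S,3S,4R,5R,7R)-5-ethenyl-7-methyl-4-(2-methylprop-2-en-1-yl)-3-(propan-2-yl)-8-oxabicyclo[5.1.0]octan-2-ol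
Conditions: VO(acac)2 (cat.), t-BuOOH, CH2Cl2, 0 °C to rt
Reagents that add atoms: tert-butyl hydroperoxide, CC(C)(C)OO
Why: Vanadium-catalysed epoxidation is delivered by the allylic hydroxyl to its own face, which sets the methyl-bearing carbinol carbon with its oxygen cis to the secondary alcohol and leaves the two isolated alkenes untouched.

Step 11
Reactants: 14 epoxy alcohol
Product: 15 (1R,3R,4S,5R,6R)-6-ethenyl-1-methyl-5-(2-methylprop-2-en-1-yl)-4-(propan-2-yl)cycloheptane-1,3-diol
Conditions: NaAlH2(OCH2CH2OCH3)2, THF, 0 °C to rt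
Reagents that add atoms: none
Why: Hydride is delivered from the aluminium alkoxide to the epoxide carbon next to the carbinol (the other one is fully substituted), so the tertiary C–O bond and its configuration are kept and the cis-1,3-diol results.

Step 12
Reactants: 15 diol; 16 3-(benzyloxy)-4-methoxybenzoic acid
Product: 17 (1R,2S,3R,4R,6R)-4-ethenyl-6-hydroxy-6-methyl-3-(2-methylprop-2-en-1-yl)-2-(propan-2-yl)cycloheptyl 3-(benzyloxy)-4-methoxybenzoate
Conditions: 16, 2,4,6-Cl3C6H2COCl, Et3N, THF, rt; then 15, DMAP, toluene, 40 °C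
Reagents that add atoms: none
Why: Yamaguchi esterification should acylate only the secondary hydroxyl, the tertiary one being too hindered, with retention of configuration.

Step 13
Reactants: 17 diene ester
Product: 19 (1R,2S,3R,4S,6R)-6-hydroxy-4-(hydroxymethyl)-6-methyl-3-(2-oxopropyl)-2-(propan-2-yl)cycloheptyl 3-(benzyloxy)-4-methoxybenzoate, via keto aldehyde 18 (not isolated)
Conditions: O3, CH2Cl2, −78 °C; PPh3, to rt; then NaBH(OAc)3, AcOH, 0 °C to rt
Reagents that add atoms: ozone, [O-][O+]=O
Why: Ozonolysis cleaves both terminal alkenes to the aldehyde and the methyl ketone, and NaBH(OAc)3 then reduces only the aldehyde because simple ketones are inert to this hydride.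

Step 14
Reactants: 19 hydroxy ketone
Product: 20 (1R,2S,3S,4S,6R)-6-hydroxy-6-methyl-3-(2-oxopropyl)-4-[(phenylsulfanyl)methyl]-2-(propan-2-yl)cycloheptyl 3-(benzyloxy)-4-methoxybenzoate
Conditions: PhSSPh, n-Bu3P, THF, rt
Reagents that add atoms: diphenyl disulfide, c1ccc(SSc2ccccc2)cc1
Why: Hata thioetherification (phosphonium activation of the primary alcohol, then SN2 by thiophenolate) converts only the primary hydroxyl; tertiary hydroxyl, ketone and ester are inert.

Step 15
Reactants: 20 phenyl sulfide
Product: 21 diphenylsulfonium trifluoromethanesulfonate of 20 (CH2–S+Ph2 in place of CH2–SPh; ring configuration unchanged)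
Conditions: Ph2I+ CF3SO3−, Cu(OAc)2 (5 mol %), 1,2-dichloroethane, 70–90 °C
Reagents that add atoms: diphenyliodonium trifluoromethanesulfonate, c1ccc([I+]c2ccccc2)cc1.[O-]S(=O)(=O)C(F)(F)F
Why: Copper-catalysed S-arylation of the sulfide by the diaryliodonium salt gives the alkyldiphenylsulfonium salt, whose only α-hydrogens sit on the CH2 that is to become the oxirane CH.

Step 16
Reactants: 21 sulfonium salt
Product: 24 O-benzyl ether of the target, via sulfonium ylide 22 (not isolated), via betaine 23 (not isolated)
Conditions: phosphazene base P2-Et, EtN=P(NMe2)2–N=P(NMe2)3 (1.1 equiv), CH2Cl2, −78 to 0 °C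
Reagents that add atoms: none
Why: The base removes a proton from the CH2 next to sulfur, by far the most acidic site (well below the ketone α-CH and the tertiary OH), to give ylide 22; its carbanion adds to the methyl ketone on the neighbouring ring carbon (5-exo-trig, cyclopentane) to give betaine 23, whose alkoxide displaces Ph2S with inversion (3-exo-tet, oxirane). This is a Johnson–Corey–Chaykovsky epoxidation run intramolecularly, the reaction type known from epoxy-annulations of tethered sulfonium ylides with ketones and from alkyldiphenylsulfonium ylides with ketones. Both new stereocentres are controlled by the two trans ring-fusion carbons: in the forming cyclopentane the bulky Ph2S+ should take the side trans to the adjacent ring C–C bond (cis to the ring-fusion H), only the betaine with O− anti to S+ can close, and inversion at the CH carbon then places the oxirane oxygen anti to that ring-fusion H, on the face of the tertiary OH, with the methyl on the other face. The step needs ylide formation to beat enolisation and β-elimination, which the acidity gap, the weak non-nucleophilic base and the low temperature should secure, and it needs the anti betaine, the only one that leads on to product. The aryl ester, benzyl ether and free tertiary alcohol are not touched by this base.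

Step 17
Reactants: 24 O-benzyl ether of the target
Product: 25 target CNP0106636.1
Conditions: H2 (1 atm), Pd/C, EtOAc, rt
Reagents that add atoms: none
Why: Hydrogenolysis cleaves the benzyl aryl ether, while the trisubstituted aliphatic oxirane, the ester and the tertiary alcohol are stable under neutral conditions.

**Compound list**

1 | 3-methylbutanal | CC(C)CC=O | starting material
2 | but-3-en-2-one (methyl vinyl ketone) | CC(=O)C=C | starting material
3 | (2S)-5-oxo-2-(propan-2-yl)hexanal | O=C[C@H](C(C)C)CCC(C)=O | intermediate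
4 | (4S)-4-(propan-2-yl)cyclohex-2-en-1-one ((S)-cryptone) | O=C1C=C[C@H](C(C)C)CC1 | intermediate
5 | trimethyl{[(3S,4S)-3-(2-methylprop-2-en-1-yl)-4-(propan-2-yl)cyclohex-1-en-1-yl]oxy}silane (3,4-trans) | C[Si](C)(C)OC1=C[C@@H](CC(C)=C)[C@H](C(C)C)CC1 | intermediate
6 | trimethyl{[5-(2-methylprop-2-en-1-yl)-4-(propan-2-yl)bicyclo[4.1.0]heptan-1-yl]oxy}silane (4,5-trans; cyclopropane anti to the 2-methylallyl group) | C[Si](C)(C)O[C@@]12C[C@@H]1[C@@H](CC(C)=C)[C@H](C(C)C)CC2 | intermediate
7 | 3-chloro-4-(2-methylprop-2-en-1-yl)-5-(propan-2-yl)cycloheptan-1-one (4,5-trans as in 8; epimers at the chlorine-bearing carbon) | O=C1CC(Cl)[C@@H](CC(C)=C)[C@H](C(C)C)CC1 | intermediate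
8 | (4R,5S)-4-(2-methylprop-2-en-1-yl)-5-(propan-2-yl)cyclohept-2-en-1-one | O=C1C=C[C@@H](CC(C)=C)[C@H](C(C)C)CC1 | intermediate
9 | (3R,4S,5S)-3-ethenyl-4-(2-methylprop-2-en-1-yl)-5-(propan-2-yl)cycloheptan-1-one | O=C1C[C@H](C=C)[C@@H](CC(C)=C)[C@H](C(C)C)CC1 | intermediate
10 | (4R,5R,6R)-6-ethenyl-5-(2-methylprop-2-en-1-yl)-4-(propan-2-yl)cyclohept-2-en-1-one | O=C1C[C@H](C=C)[C@@H](CC(C)=C)[C@H](C(C)C)C=C1 | intermediate
11 | (4R,5R,6R)-6-ethenyl-1-methyl-5-(2-methylprop-2-en-1-yl)-4-(propan-2-yl)cyclohept-2-en-1-ol (both C1 epimers) | CC1(O)C[C@H](C=C)[C@@H](CC(C)=C)[C@H](C(C)C)C=C1 | intermediate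
12 | (5R,6R,7S)-5-ethenyl-3-methyl-6-(2-methylprop-2-en-1-yl)-7-(propan-2-yl)cyclohept-2-en-1-one | O=C1C=C(C)C[C@H](C=C)[C@@H](CC(C)=C)[C@@H]1C(C)C | intermediate
13 | (1S,5R,6R,7S)-5-ethenyl-3-methyl-6-(2-methylprop-2-en-1-yl)-7-(propan-2-yl)cyclohept-2-en-1-ol | O[C@@H]1C=C(C)C[C@H](C=C)[C@@H](CC(C)=C)[C@@H]1C(C)C | intermediate
14 | (1S,2S,3S,4R,5R,7R)-5-ethenyl-7-methyl-4-(2-methylprop-2-en-1-yl)-3-(propan-2-yl)-8-oxabicyclo[5.1.0]octan-2-ol | O[C@@H]1[C@@H]2O[C@]2(C)C[C@H](C=C)[C@@H](CC(C)=C)[C@@H]1C(C)C | intermediate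
15 | (1R,3R,4S,5R,6R)-6-ethenyl-1-methyl-5-(2-methylprop-2-en-1-yl)-4-(propan-2-yl)cycloheptane-1,3-diol | O[C@@H]1C[C@](C)(O)C[C@H](C=C)[C@@H](CC(C)=C)[C@@H]1C(C)C | intermediate
16 | 3-(benzyloxy)-4-methoxybenzoic acid | COc1ccc(C(=O)O)cc1OCc1ccccc1 | starting material
17 | (1R,2S,3R,4R,6R)-4-ethenyl-6-hydroxy-6-methyl-3-(2-methylprop-2-en-1-yl)-2-(propan-2-yl)cycloheptyl 3-(benzyloxy)-4-methoxybenzoate | COc1ccc(C(=O)O[C@@H]2C[C@](C)(O)C[C@H](C=C)[C@@H](CC(C)=C)[C@@H]2C(C)C)cc1OCc1ccccc1 | intermediate
18 | (1R,2S,3S,4S,6R)-4-formyl-6-hydroxy-6-methyl-3-(2-oxopropyl)-2-(propan-2-yl)cycloheptyl 3-(benzyloxy)-4-methoxybenzoate | COc1ccc(C(=O)O[C@@H]2C[C@](C)(O)C[C@H](C=O)[C@@H](CC(C)=O)[C@@H]2C(C)C)cc1OCc1ccccc1 | intermediate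
19 | (1R,2S,3R,4S,6R)-6-hydroxy-4-(hydroxymethyl)-6-methyl-3-(2-oxopropyl)-2-(propan-2-yl)cycloheptyl 3-(benzyloxy)-4-methoxybenzoate | COc1ccc(C(=O)O[C@@H]2C[C@](C)(O)C[C@H](CO)[C@@H](CC(C)=O)[C@@H]2C(C)C)cc1OCc1ccccc1 | intermediate
20 | (1R,2S,3S,4S,6R)-6-hydroxy-6-methyl-3-(2-oxopropyl)-4-[(phenylsulfanyl)methyl]-2-(propan-2-yl)cycloheptyl 3-(benzyloxy)-4-methoxybenzoate | COc1ccc(C(=O)O[C@@H]2C[C@](C)(O)C[C@H](CSc3ccccc3)[C@@H](CC(C)=O)[C@@H]2C(C)C)cc1OCc1ccccc1 | intermediate
21 | diphenylsulfonium trifluoromethanesulfonate of 20 (CH2–S+Ph2 in place of CH2–SPh; ring configuration as in 20) | COc1ccc(C(=O)O[C@@H]2C[C@](C)(O)C[C@H](C[S+](c3ccccc3)c3ccccc3)[C@@H](CC(C)=O)[C@@H]2C(C)C)cc1OCc1ccccc1.[O-]S(=O)(=O)C(F)(F)F | intermediate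
22 | sulfonium ylide of 21 (carbanion on the CH attached to S+) | COc1ccc(C(=O)O[C@@H]2C[C@](C)(O)C[C@H]([CH-][S+](c3ccccc3)c3ccccc3)[C@@H](CC(C)=O)[C@@H]2C(C)C)cc1OCc1ccccc1 | intermediate
23 | betaine: trans-fused cyclopentane bearing the tertiary alkoxide (methyl on the same carbon) and, on the next carbon, Ph2S+ trans to O− | COc1ccc(C(=O)O[C@@H]2C[C@](C)(O)C[C@H]3[C@@H](C[C@@](C)([O-])[C@@H]3[S+](c4ccccc4)c4ccccc4)[C@@H]2C(C)C)cc1OCc1ccccc1 | intermediate
24 | O-benzyl ether of the target: 3-(benzyloxy)-4-methoxybenzoate of the oxirane-fused trans-hydroazulene alcohol (acyloxy, isopropyl, tertiary hydroxyl and oxirane oxygen all on one face) | COc1ccc(C(=O)O[C@@H]2C[C@](C)(O)C[C@H]3[C@@H](C[C@@]4(C)O[C@@H]34)[C@@H]2C(C)C)cc1OCc1ccccc1 | intermediate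
25 | CNP0106636.1: 3-hydroxy-4-methoxybenzoate of the same oxirane-fused trans-hydroazulene alcohol | COc1ccc(C(=O)O[C@@H]2C[C@](C)(O)C[C@H]3[C@@H](C[C@@]4(C)O[C@@H]34)[C@@H]2C(C)C)cc1O | target

**Totals.** Total step count: 17. Longest linear sequence: 17 steps (from 1 and 2 to 25; acid 16 is bought).

**Steps most likely to fail**

Step 16. The ylide may add through the betaine that cannot close (O− syn to S+) or with poor facial selectivity, or the salt may undergo β-elimination instead of ylide formation. The fallback sets out from diene ester 17. Ring-closing metathesis with the second-generation Grubbs catalyst (H2IMes)(PCy3)Cl2Ru=CHPh in CH2Cl2 at 40 °C would join the vinyl and 2-methylallyl groups to the trans-fused methylcyclopentene F1, forming the same C–C bond as an alkene. Epoxidation with VO(acac)2/t-BuOOH, delivered by the tertiary hydroxyl to its own face, would then give 24, where the route is rejoined.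

Step 6. Enolate formation may fail to discriminate between the two α-methylene groups, so that the wrong enone or over-oxidation results. The fallback sets out from enone 8, whose only enolisable α-position is the required one. LiN(i-Pr)2 then PhSSPh would give the α'-phenylsulfanyl enone F2. Addition of CH2=CHMgBr with CuI and Me3SiCl would give the sulfanyl ketone F3. NaIO4 would give the sulfoxide F4, and its syn-elimination in hot toluene would give 10, where the route is rejoined.

Step 15. The copper-mediated aryl transfer may stall on the hindered, functionalised sulfide, or the heated sulfonium salt may lose its alkyl group to the neighbouring hydroxyl. The fallback sets out from alcohol 19. I2/PPh3/imidazole would give the primary iodide F5, and alkylation of excess Ph2S promoted by AgOSO2CF3 in CH2Cl2 at room temperature would give 21 directly, where the route is rejoined.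

**Further compounds**

F1 | step 16 | trans-fused methylcyclopentene from ring-closing metathesis of 17 (3-(benzyloxy)-4-methoxybenzoate; configuration at the five ring stereocentres as in 17) | COc1ccc(C(=O)O[C@@H]2C[C@](C)(O)C[C@@H]3C=C(C)C[C@H]3[C@@H]2C(C)C)cc1OCc1ccccc1
F2 | step 6 | (4R,5S)-4-(2-methylprop-2-en-1-yl)-7-(phenylsulfanyl)-5-(propan-2-yl)cyclohept-2-en-1-one (C7 epimers) | O=C1C=C[C@@H](CC(C)=C)[C@H](C(C)C)CC1Sc1ccccc1
F3 | step 6 | 6-ethenyl-5-(2-methylprop-2-en-1-yl)-2-(phenylsulfanyl)-4-(propan-2-yl)cycloheptan-1-one (ring configuration as in 9; C2 epimers) | O=C1C[C@H](C=C)[C@@H](CC(C)=C)[C@H](C(C)C)CC1Sc1ccccc1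
F4 | step 6 | 6-ethenyl-5-(2-methylprop-2-en-1-yl)-2-(phenylsulfinyl)-4-(propan-2-yl)cycloheptan-1-one (ring configuration as in 9) | O=C1C[C@H](C=C)[C@@H](CC(C)=C)[C@H](C(C)C)CC1S(=O)c1ccccc1
F5 | step 15 | (1R,2S,3S,4S,6R)-6-hydroxy-4-(iodomethyl)-6-methyl-3-(2-oxopropyl)-2-(propan-2-yl)cycloheptyl 3-(benzyloxy)-4-methoxybenzoate | COc1ccc(C(=O)O[C@@H]2C[C@](C)(O)C[C@H](CI)[C@@H](CC(C)=O)[C@@H]2C(C)C)cc1OCc1ccccc1
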